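The seven-membered lactam is closed last, at the bond between its N-bound CH2 (C5) and the adjacent ring CH2 (C6). One pot removes a Boc group from a nine-membered keto-lactam, converts the lactam nitrogen with formaldehyde into an N-methylene N-acyliminium ion and lets a (Z)-vinylsilane on the lactam α-carbon (C9) capture it 7-endo, creating the bridged azepanone/azonane core. The step exploits the aminomethylene N4–C5H2 flanked by the C9a lactam carbonyl. Its precursor arises by ozonolysis of the ring-fusion enecarbamate (C1=C9a) of a hexahydroindole, itself assembled from a silyloxycyclohexenone and a serine-derived alkylzinc.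

Key step: step 16

Assumption: compounds 1 and 8 are bought as single enantiomers.
Numbering used in the text: N4, C5–C8, C9, C9a(=O) form the azepan-2-one; C9a, N4, C3, C2, C1(=O), C12, C11, C10, C9 form the nine-membered ring; O–C11, C12, C13(CH3), C14(=O) form the fused lactone; C18–C21 form the lactone on C3.

Step 1
Reactants: 1 N-Boc-O-benzyl-L-serinol
Product: 2 N-Boc-O-benzyl-L-serinal
Conditions: Dess–Martin periodinane, CH2Cl2, 0 °C → rt
Reagents that add atoms: none
Why: Dess–Martin oxidation of the primary alcohol under non-basic conditions should give the N-Boc α-amino aldehyde without loss of the α-stereocentre (later C3).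

Step 2
Reactants: 2 N-Boc-O-benzyl-L-serinal; 3 ethyl 2-(bromomethyl)prop-2-enoate
Product: 5 (S,S)-α-methylene-γ-butyrolactone carbamate, via hydroxy ester 4 (not isolated)
Conditions: indium powder, THF/H2O 1:1, rt; then p-TsOH·H2O (cat.), CH2Cl2, rt
Reagents that add atoms: none
Why: Barbier-type allylation followed by acid-catalysed lactonisation; the NH-carbamate aldehyde should react through a chelated (Cram-cyclic) arrangement that gives the syn (threo) adduct and so the S carbinol centre (C18), the minor anti isomer being removed at the lactone stage.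

Step 3
Reactants: 5 (S,S)-α-methylene-γ-butyrolactone carbamate
Product: 6 cis-α-methyl-γ-butyrolactone amino alcohol carbamate
Conditions: H2 (1 atm), Pd/C (10%), MeOH, rt
Reagents that add atoms: none
Why: Catalytic hydrogenation should add H2 to the exocyclic alkene from the lactone face remote from the C18 substituent, giving the cis-2,4-disubstituted lactone (C20 S), while the benzyl ether is hydrogenolysed in the same operation.

Step 4
Reactants: 6 cis-α-methyl-γ-butyrolactone amino alcohol carbamate
Product: 7 β-carbamoyl alkyl iodide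
Conditions: I2, PPh3, imidazole, CH2Cl2, 0 °C → rt
Reagents that add atoms: iodine, II
Why: Appel-type iodination converts the primary alcohol into the iodide without touching any stereocentre.

Step 5
Reactants: 8 (4R)-4-(tert-butyldimethylsilyloxy)cyclohex-2-en-1-one; 9 (3-bromoprop-1-yn-1-yl)trimethylsilane
Product: 11 (2R,3R,4R)-4-(tert-butyldimethylsilyloxy)-3-ethyl-2-[3-(trimethylsilyl)prop-2-ynyl]cyclohexanone, via lithium enolate 10 (not isolated)
Conditions: Et2CuLi (from EtLi and CuI), Et2O, −78 °C; then 9, HMPA, THF, −78 → −20 °C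
Reagents that add atoms: ethyllithium (delivered as Et2CuLi), [Li]CC
Why: Three-component conjugate addition/enolate alkylation; the cuprate should add anti to the γ-silyloxy group (C10 ethyl trans to O-11) and the regiodefined enolate should be propargylated trans to the new ethyl group (C9).

Step 6
Reactants: 11 (2R,3R,4R)-4-(tert-butyldimethylsilyloxy)-3-ethyl-2-[3-(trimethylsilyl)prop-2-ynyl]cyclohexanone
Product: 13 (4R,5R,6R)-4-(tert-butyldimethylsilyloxy)-5-ethyl-6-[3-(trimethylsilyl)prop-2-ynyl]cyclohex-2-en-1-one, via silyl enol ether 12 (not isolated)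
Conditions: LDA, THF, −78 °C, then TMSCl; then Pd(OAc)2 (1.1 equiv), MeCN, rt
Reagents that add atoms: none
Why: Kinetic deprotonation at the unsubstituted α-methylene gives the less substituted silyl enol ether, and its Saegusa–Ito oxidation installs the C1=C12 enone regioselectively.

Step 7
Reactants: 13 (4R,5R,6R)-4-(tert-butyldimethylsilyloxy)-5-ethyl-6-[3-(trimethylsilyl)prop-2-ynyl]cyclohex-2-en-1-one
Product: 14 (4S,5R,6R)-2-iodo enone
Conditions: I2, pyridine, CH2Cl2, rt
Reagents that add atoms: iodine, II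
Why: Pyridine-mediated α-iodination of the enone (addition–elimination, Johnson iodination) places iodine on C1 for the cross-coupling.

Step 8
Reactants: 7 β-carbamoyl alkyl iodide; 14 (4S,5R,6R)-2-iodo enone
Product: 16 C1-alkylated enone carbamate, via alkylzinc iodide 15 (not isolated)
Conditions: Zn dust, DMF, rt; then 14, Pd2(dba)3 (2.5 mol%), SPhos (10 mol%), DMF, 40 °C
Reagents that add atoms: none
Why: Zinc insertion gives a carbamate-stabilised β-amino alkylzinc iodide that should undergo Negishi sp3–sp2 coupling with the α-iodoenone, forming C1–C2 with the serine-derived C3 centre intact.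

Step 9
Reactants: 16 C1-alkylated enone carbamate
Product: 17 γ-hydroxy enone carbamate
Conditions: HF·pyridine, pyridine, THF, 0 °C → rt
Reagents that add atoms: none
Why: Buffered HF·pyridine desilylation should cleave the secondary TBS ether while the C(sp)–SiMe3 bond, the carbamate and the lactone survive.

Step 10
Reactants: 17 γ-hydroxy enone carbamate; 18 ethyl prop-1-enyl ether
Product: 19 mixed bromoacetal
Conditions: NBS, CH2Cl2, −40 → 0 °C
Reagents that add atoms: N-bromosuccinimide, O=C1CCC(=O)N1Br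
Why: Bromoacetalisation (NBS-induced haloetherification of the enol ether by the allylic alcohol) tethers a secondary alkyl bromide to O-11 for an Ueno–Stork cyclisation.

Step 11
Reactants: 19 mixed bromoacetal
Product: 20 cis-fused bicyclic ethyl acetal
Conditions: Bu3SnH (slow addition), AIBN (cat.), PhH, 80 °C
Reagents that add atoms: none
Why: Ueno–Stork radical cyclisation; the nucleophilic secondary radical should add 5-exo-trig to the enone β-carbon (C12) from the face of the tethering oxygen, which enforces the cis C11/C12 ring fusion.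

Step 12
Reactants: 20 cis-fused bicyclic ethyl acetal
Product: 22 cis-fused α-methyl-γ-lactone ketone, via lactol 21 (not isolated)
Conditions: CrO3, H2SO4, H2O/acetone, 0 °C; then DBU (cat.), PhMe, rt
Reagents that add atoms: water, O
Why: Jones oxidation hydrolyses the acetal and oxidises the lactol to the γ-lactone, and DBU should then equilibrate the α-methyl group to the convex face (C13 S) and keep the C9 substituent trans to ethyl.

Step 13
Reactants: 22 cis-fused α-methyl-γ-lactone ketone
Product: 23 bicyclic N-Boc enecarbamate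
Conditions: PPTS (cat.), PhMe, 4 Å MS, 90 °C
Reagents that add atoms: none
Why: Acid-catalysed cyclodehydration of the γ-carbamoyl ketone gives the enecarbamate, and allylic strain with the N-Boc group should place the double bond inside the five-membered ring (C1=C9a), which also erases the C1 stereocentre.

Step 14
Reactants: 23 bicyclic N-Boc enecarbamate
Product: 25 nine-membered N-Boc keto-lactam, via ozonide 24 (not isolated)
Conditions: O3, CH2Cl2, −78 °C; then Me2S, −78 °C → rt
Reagents that add atoms: ozone, [O-][O+]=O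
Why: Ozonolysis of the electron-rich tetrasubstituted enecarbamate cleaves C1=C9a into the C1 ketone and the C9a lactam carbonyl, expanding the fused 6/5 system to the nine-membered ring while the silylalkyne reacts far more slowly.

Step 15
Reactants: 25 nine-membered N-Boc keto-lactam
Product: 26 (Z)-vinylsilane N-Boc keto-lactam
Conditions: H2 (1 atm), Pd/CaCO3 poisoned with Pb(OAc)2, quinoline, EtOAc, rt
Reagents that add atoms: none
Why: Lindlar semihydrogenation adds H2 syn to the silylalkyne and should give the (Z)-vinylsilane needed for endocyclic ring closure.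

Step 16
Reactants: 26 (Z)-vinylsilane N-Boc keto-lactam
Product: 30 6,7-didehydro bridged keto-lactam, via NH-lactam 27 (not isolated), via N-hydroxymethyl lactam 28 (not isolated), via N-acyliminium ion 29 (not isolated)
Conditions: TFA, CH2Cl2, 0 °C → rt; then (CH2O)n, TFA, 25 → 40 °C
Reagents that add atoms: paraformaldehyde (as formaldehyde), C=O
Why: TFA cleaves the Boc group from the imide-type nitrogen, formaldehyde N-hydroxymethylates the secondary lactam and acid ionises the hemiaminal to the N-methylene N-acyliminium ion, whose CH2 carbon (C5) is attacked by the silicon-bearing vinyl carbon (C6), after which the β-silyl cation at C7 loses Me3Si to leave the cis C6=C7 alkene. The closest known reaction type is the N-acyliminium–vinylsilane cyclisation (amidoalkylation with a vinylsilane terminator). One ring is closed, the azepan-2-one, in the 7-endo-trig mode with respect to both the iminium ion and the vinylsilane, which turns the monocyclic nine-membered lactam into the N4/C9-bridged bicycle. No stereocentre is created, since C5, C6 and C7 are not stereogenic and C3, C9, C12 and the other centres are only carried through. The step needs endo regioselectivity, which should be secured by the β-silicon effect (ipso attack gives the stabilised cation) and by the (Z)-geometry that places silicon where the ring bond must form, and it needs the vinylsilane to outrun the enol of the C1 ketone, which the short tether from C9 to the N–CH2 group and the low enol content in TFA should secure.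

Step 17
Reactants: 30 6,7-didehydro bridged keto-lactam
Product: 31 CNP0311700.2 (target)
Conditions: H2 (1 atm), Pd/C (10%), EtOAc, rt
Reagents that add atoms: none
Why: Catalytic hydrogenation saturates the disubstituted cis ring alkene under neutral conditions that leave the ketone, the lactam, both lactones and the epimerisable C12 centre untouched.

Compound list
1 | tert-butyl N-[(2R)-1-(benzyloxy)-3-hydroxypropan-2-yl]carbamate (N-Boc-O-benzyl-L-serinol) | c1ccccc1COC[C@@H](CO)NC(=O)OC(C)(C)C | starting material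
2 | tert-butyl N-[(2S)-1-(benzyloxy)-3-oxopropan-2-yl]carbamate | c1ccccc1COC[C@@H](C=O)NC(=O)OC(C)(C)C | intermediate
3 | ethyl 2-(bromomethyl)prop-2-enoate | C=C(CBr)C(=O)OCC | starting material
4 | ethyl (4S,5S)-6-(benzyloxy)-5-[(tert-butoxycarbonyl)amino]-4-hydroxy-2-methylidenehexanoate | c1ccccc1COC[C@@H]([C@@H](O)CC(=C)C(=O)OCC)NC(=O)OC(C)(C)C | intermediate (not isolated)
5 | tert-butyl N-[(1S)-2-(benzyloxy)-1-[(2S)-4-methylidene-5-oxooxolan-2-yl]ethyl]carbamate | c1ccccc1COC[C@@H]([C@@H]2CC(=C)C(=O)O2)NC(=O)OC(C)(C)C | intermediate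
6 | tert-butyl N-[(1S)-2-hydroxy-1-[(2S,4S)-4-methyl-5-oxooxolan-2-yl]ethyl]carbamate | OC[C@@H]([C@@H]1C[C@H](C)C(=O)O1)NC(=O)OC(C)(C)C | intermediate
7 | tert-butyl N-[(1R)-2-iodo-1-[(2S,4S)-4-methyl-5-oxooxolan-2-yl]ethyl]carbamate | IC[C@@H]([C@@H]1C[C@H](C)C(=O)O1)NC(=O)OC(C)(C)C | intermediate
8 | (4R)-4-[(tert-butyldimethylsilyl)oxy]cyclohex-2-en-1-one | O=C1C=C[C@H](O[Si](C)(C)C(C)(C)C)CC1 | starting material
9 | (3-bromoprop-1-yn-1-yl)trimethylsilane | C[Si](C)(C)C#CCBr | starting material
10 | lithium (3R,4R)-4-[(tert-butyldimethylsilyl)oxy]-3-ethylcyclohex-1-en-1-olate | CC[C@H]1[C@H](O[Si](C)(C)C(C)(C)C)CCC([O-])=C1.[Li+] | intermediate (not isolated)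
11 | (2R,3R,4R)-4-[(tert-butyldimethylsilyl)oxy]-3-ethyl-2-[3-(trimethylsilyl)prop-2-yn-1-yl]cyclohexan-1-one | CC[C@H]1[C@H](O[Si](C)(C)C(C)(C)C)CCC(=O)[C@@H]1CC#C[Si](C)(C)C | intermediate
12 | kinetic trimethylsilyl enol ether of 11 (enol ether C=C towards the CH2 side, stereocentres as in 11) | CC[C@H]1[C@H](O[Si](C)(C)C(C)(C)C)CC=C(O[Si](C)(C)C)[C@@H]1CC#C[Si](C)(C)C | intermediate (not isolated)
13 | (4R,5R,6R)-4-[(tert-butyldimethylsilyl)oxy]-5-ethyl-6-[3-(trimethylsilyl)prop-2-yn-1-yl]cyclohex-2-en-1-one | CC[C@H]1[C@H](O[Si](C)(C)C(C)(C)C)C=CC(=O)[C@@H]1CC#C[Si](C)(C)C | intermediate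
14 | (4S,5R,6R)-4-[(tert-butyldimethylsilyl)oxy]-5-ethyl-2-iodo-6-[3-(trimethylsilyl)prop-2-yn-1-yl]cyclohex-2-en-1-one | CC[C@H]1[C@H](O[Si](C)(C)C(C)(C)C)C=C(I)C(=O)[C@@H]1CC#C[Si](C)(C)C | intermediate
15 | {(2R)-2-[(tert-butoxycarbonyl)amino]-2-[(2S,4S)-4-methyl-5-oxooxolan-2-yl]ethyl}zinc iodide | I[Zn]C[C@@H]([C@@H]1C[C@H](C)C(=O)O1)NC(=O)OC(C)(C)C | intermediate (not isolated)
16 | tert-butyl N-[(1S)-2-[(3S,4R,5R)-3-[(tert-butyldimethylsilyl)oxy]-4-ethyl-6-oxo-5-[3-(trimethylsilyl)prop-2-yn-1-yl]cyclohex-1-en-1-yl]-1-[(2S,4S)-4-methyl-5-oxooxolan-2-yl]ethyl]carbamate | CC[C@H]1[C@H](O[Si](C)(C)C(C)(C)C)C=C(C[C@@H]([C@@H]2C[C@H](C)C(=O)O2)NC(=O)OC(C)(C)C)C(=O)[C@@H]1CC#C[Si](C)(C)C | intermediate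
17 | tert-butyl N-[(1S)-2-[(3S,4R,5R)-4-ethyl-3-hydroxy-6-oxo-5-[3-(trimethylsilyl)prop-2-yn-1-yl]cyclohex-1-en-1-yl]-1-[(2S,4S)-4-methyl-5-oxooxolan-2-yl]ethyl]carbamate | CC[C@H]1[C@H](O)C=C(C[C@@H]([C@@H]2C[C@H](C)C(=O)O2)NC(=O)OC(C)(C)C)C(=O)[C@@H]1CC#C[Si](C)(C)C | intermediate
18 | ethyl prop-1-en-1-yl ether (E/Z mixture) | CCOC=CC | starting material
19 | mixed bromoacetal of 17: O-11 carries CH(OEt)–CH(CH3)Br (diastereomer mixture at the two new centres) | CC[C@H]1[C@H](OC(OCC)C(C)Br)C=C(C[C@@H]([C@@H]2C[C@H](C)C(=O)O2)NC(=O)OC(C)(C)C)C(=O)[C@@H]1CC#C[Si](C)(C)C | intermediate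
20 | bicyclic ethyl acetal: ring O–CH(OEt)–C13H(CH3)–C12 cis-fused at C11/C12 to the cyclohexanone, C1 bearing the carbamate side chain (epimers at C1, C13 and the acetal carbon) | CC[C@H]1[C@@H]2OC(OCC)C(C)[C@@H]2C(C[C@@H]([C@@H]3C[C@H](C)C(=O)O3)NC(=O)OC(C)(C)C)C(=O)[C@@H]1CC#C[Si](C)(C)C | intermediate
21 | lactol corresponding to 20 (OH in place of OEt) | CC[C@H]1[C@@H]2OC(O)C(C)[C@@H]2C(C[C@@H]([C@@H]3C[C@H](C)C(=O)O3)NC(=O)OC(C)(C)C)C(=O)[C@@H]1CC#C[Si](C)(C)C | intermediate (not isolated)
22 | cis-fused α-methyl-γ-lactone cyclohexanone: C9 silylpropargyl, C10 ethyl, C13 methyl on the convex face, C1 (both epimers) bearing CH2–CH(NHBoc)–lactone; C3, C9–C13, C18, C20 arranged as in 31 | CC[C@H]1[C@@H]2OC(=O)[C@@H](C)[C@@H]2C(C[C@@H]([C@@H]3C[C@H](C)C(=O)O3)NC(=O)OC(C)(C)C)C(=O)[C@@H]1CC#C[Si](C)(C)C | intermediate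
23 | bicyclic N-Boc enecarbamate (hexahydroindole with C1=C9a, fused lactone and C3 lactone; stereocentres as in 31) | CC[C@H]1[C@@H]2OC(=O)[C@@H](C)[C@@H]2C3=C([C@@H]1CC#C[Si](C)(C)C)N(C(=O)OC(C)(C)C)[C@@H](C3)[C@@H]4C[C@H](C)C(=O)O4 | intermediate
24 | secondary ozonide (1,2,4-trioxolane across C1 and C9a) of 23 | CC[C@H]1[C@@H]2OC(=O)[C@@H](C)[C@@H]2C35OOC(O5)([C@@H]1CC#C[Si](C)(C)C)N(C(=O)OC(C)(C)C)[C@@H](C3)[C@@H]4C[C@H](C)C(=O)O4 | intermediate (not isolated)
25 | nine-membered N-Boc keto-lactam with C9 silylpropargyl group (stereocentres as in 31) | CC[C@H]1[C@@H]2OC(=O)[C@@H](C)[C@@H]2C(=O)C[C@@H]([C@@H]3C[C@H](C)C(=O)O3)N(C(=O)OC(C)(C)C)C(=O)[C@@H]1CC#C[Si](C)(C)C | intermediate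
26 | nine-membered N-Boc keto-lactam with C9 (Z)-3-(trimethylsilyl)allyl group | CC[C@H]1[C@@H]2OC(=O)[C@@H](C)[C@@H]2C(=O)C[C@@H]([C@@H]3C[C@H](C)C(=O)O3)N(C(=O)OC(C)(C)C)C(=O)[C@@H]1C/C=C\[Si](C)(C)C | intermediate
27 | NH keto-lactam (26 without Boc) | CC[C@H]1[C@@H]2OC(=O)[C@@H](C)[C@@H]2C(=O)C[C@@H]([C@@H]3C[C@H](C)C(=O)O3)NC(=O)[C@@H]1C/C=C\[Si](C)(C)C | intermediate (not isolated)
28 | N-(hydroxymethyl) keto-lactam | CC[C@H]1[C@@H]2OC(=O)[C@@H](C)[C@@H]2C(=O)C[C@@H]([C@@H]3C[C@H](C)C(=O)O3)N(CO)C(=O)[C@@H]1C/C=C\[Si](C)(C)C | intermediate (not isolated)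
29 | N-methylene N-acyliminium trifluoroacetate | CC[C@H]1[C@@H]2OC(=O)[C@@H](C)[C@@H]2C(=O)C[C@@H]([C@@H]3C[C@H](C)C(=O)O3)[N+](=C)C(=O)[C@@H]1C/C=C\[Si](C)(C)C.[O-]C(=O)C(F)(F)F | intermediate (not isolated)
30 | 6,7-didehydro target (bridged keto-lactam with cis C6=C7 in the seven-membered ring) | CC[C@H]1[C@@H]2OC(=O)[C@@H](C)[C@@H]2C(=O)C[C@@H]([C@@H]2C[C@H](C)C(=O)O2)N2C/C=C\C[C@H]1C2=O | intermediate
31 | CNP0311700.2, (3S,9R,10R,11S,12S,13S,18S,20S) in the numbering above | CC[C@H]1[C@@H]2OC(=O)[C@@H](C)[C@@H]2C(=O)C[C@@H]([C@@H]2C[C@H](C)C(=O)O2)N2CCCC[C@H]1C2=O | target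

Total step count: 17. Longest linear sequence: 14 steps (from 1 through steps 1–4 and 8–17).

Steps most likely to fail

Step 16. The hindered lactam may hydroxymethylate slowly, the vinylsilane may protodesilylate in TFA before it cyclises, and the newly unveiled C1 ketone may enolise under acid and epimerise C12. The fallback forms the same bond one oxidation level lower, before the ring expansion, so that the ketone appears only in a final neutral oxidation. It sets out from 22 and comes back at 30. Semihydrogenation of 22 (H2, Pd/CaCO3 poisoned with Pb(OAc)2, quinoline) would give the (Z)-vinylsilane ketone F1. TFA then removes the Boc group, and on buffering with NaOAc the amine should condense onto the ring ketone faster than it attacks the neighbouring lactone, giving the bicyclic 1-pyrroline F2. With paraformaldehyde and TFA in MeCN at 70 °C the imine nitrogen is methylenated and the N-methylene enaminium ion is captured 7-endo by the vinylsilane (iminium–vinylsilane cyclisation at the amine level), giving the tricyclic ring-fusion enamine F3. Photo-oxygenation of F3 (O2, tetraphenylporphyrin, hν, CH2Cl2, −78 °C → rt) should cleave the C1=C9a enamine through its dioxetane to 30.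

Step 11. The secondary radical may be reduced before it cyclises, stannyl radicals may add to the silylalkyne, and control at C13 may be poor. The fallback replaces the radical closure by an ionic intramolecular Michael addition. It sets out from 17 and comes back at 22. Esterification of 17 with 3-methoxy-2-methyl-3-oxopropanoic acid (DCC, DMAP, CH2Cl2) gives the methylmalonate ester F4. Cs2CO3 in MeCN should close the cis-fused ring by 5-exo Michael addition of the malonate carbon to C12, giving the lactone ester F5. Krapcho dealkoxycarbonylation (LiCl, wet DMSO, 120 °C) followed by DBU equilibration leads to 22.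

Step 14. Ozone may over-oxidise the silylalkyne, or the ozonide may fragment abnormally. The fallback cleaves the same bond by epoxidation and glycol cleavage. It sets out from 23 and comes back at 25. Dimethyldioxirane in acetone at −78 → 0 °C, followed by water, should epoxidise only the enecarbamate and hydrate the epoxide to the hydroxy hemiaminal diol F6. NaIO4 in THF/H2O then cleaves the C1–C9a glycol to 25.

Further compounds
F1 | step 16 | (Z)-vinylsilane ketone (22 with the silylalkyne reduced to the cis alkene) | CC[C@H]1[C@@H]2OC(=O)[C@@H](C)[C@@H]2C(C[C@@H]([C@@H]3C[C@H](C)C(=O)O3)NC(=O)OC(C)(C)C)C(=O)[C@@H]1C/C=C\[Si](C)(C)C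
F2 | step 16 | bicyclic 1-pyrroline (cyclic imine N4=C9a, C1 epimers) | CC[C@H]1[C@@H]2OC(=O)[C@@H](C)[C@@H]2C3C[C@@H]([C@@H]4C[C@H](C)C(=O)O4)N=C3[C@@H]1C/C=C\[Si](C)(C)C
F3 | step 16 | tricyclic ring-fusion enamine (C1=C9a, cis C6=C7 azepine ring) | CC[C@H]1[C@@H]2OC(=O)[C@@H](C)[C@@H]2C3=C4N(C/C=C\C[C@H]14)[C@@H](C3)[C@@H]5C[C@H](C)C(=O)O5
F4 | step 11 | methylmalonate ester of 17 (O-11 acylated by CH(CH3)(CO2CH3)C(=O)) | CC[C@H]1[C@H](OC(=O)C(C)C(=O)OC)C=C(C[C@@H]([C@@H]2C[C@H](C)C(=O)O2)NC(=O)OC(C)(C)C)C(=O)[C@@H]1CC#C[Si](C)(C)C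
F5 | step 11 | cis-fused lactone ester (C13 bearing CH3 and CO2CH3) | CC[C@H]1[C@@H]2OC(=O)C(C)(C(=O)OC)[C@@H]2C(C[C@@H]([C@@H]3C[C@H](C)C(=O)O3)NC(=O)OC(C)(C)C)C(=O)[C@@H]1CC#C[Si](C)(C)C
F6 | step 14 | hydroxy hemiaminal diol (C1–OH, C9a–OH, N-Boc) | CC[C@H]1[C@@H]2OC(=O)[C@@H](C)[C@@H]2C3(O)C(O)([C@@H]1CC#C[Si](C)(C)C)N(C(=O)OC(C)(C)C)[C@@H](C3)[C@@H]4C[C@H](C)C(=O)O4
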